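**Strategy.** Everything rests on the C8–C8'' biaryl bond, whose four ortho carbons (C7, C8a, C7'', C8a'') all carry oxygen. Both termini are innately nucleophilic, so the finished acacetin half is polarity-reversed as a flavon-8-yllead triacetate; in one operation its C8 is transferred to the carbon ortho to the free hydroxyl of symmetrical 3,5-dibenzyloxyphenol. The exploited feature is O1'' on C8a'' of the second ring A, flanked by C8'' and C4a'': as the free phenol oxygen it binds lead and directs the aryl group to C8'', while its other, equivalent ortho carbon later becomes C4a'' when the second ring C is closed by Friedel–Crafts acylation. The axis forms as the racemate.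

Key step: step 6

Assumption: the given structure carries no descriptor for the C8–C8'' axis, so the racemic atropisomer mixture is taken as the goal, and 3,5-bis(benzyloxy)phenol is taken as a purchasable compound.

**Step 1**
Reactants: 1 phloroglucinol; 2 ethyl 3-(4-methoxyphenyl)-3-oxopropanoate
Product: 3 acacetin (5,7-dihydroxy-4'-methoxyflavone)
Conditions: neat, 2 (1.5 equiv), microwave or sand bath, 240 °C, N2
Reagents that add atoms: none
Why: Mentzer pyrone synthesis, in which thermal loss of ethanol lets the aroylacetyl unit acylate a ring carbon of 1 and a phenol oxygen then condenses with the aryl ketone, the threefold symmetry of 1 allowing only one flavone and the absence of acid disfavouring the coumarin pathway.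

**Step 2**
Reactants: 3 acacetin
Product: 4 5,7-bis(benzyloxy)-4'-methoxyflavone
Conditions: BnBr (3 equiv), K2CO3 (4 equiv), Bu4NI (cat.), DMF, 80 °C
Reagents that add atoms: benzyl bromide, BrCc1ccccc1
Why: Williamson ether synthesis in which the acidic 7-OH reacts first and excess reagent with heat should overcome the hydrogen bond between the 5-OH and the C4 carbonyl.

**Step 3**
Reactants: 4 5,7-bis(benzyloxy)-4'-methoxyflavone
Product: 5 5,7-bis(benzyloxy)-8-iodo-4'-methoxyflavone
Conditions: NIS (1.05 equiv), TFA (0.2 equiv), MeCN–CH2Cl2, 0 °C to rt, dark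
Reagents that add atoms: N-iodosuccinimide, O=C1CCC(=O)N1I
Why: Electrophilic aromatic iodination of ring A, the most electron-rich ring, where C8 (between O7 and the ring oxygen O1) is the established site once O5 is alkylated and is less shielded than C6, which lies between two benzyloxy groups.

**Step 4**
Reactants: 5 5,7-bis(benzyloxy)-8-iodo-4'-methoxyflavone
Product: 6 5,7-bis(benzyloxy)-4'-methoxy-8-(tributylstannyl)flavone
Conditions: (Bu3Sn)2 (1.5 equiv), Pd(PPh3)4 (10 mol%), toluene, 110 °C
Reagents that add atoms: hexabutylditin, CCCC[Sn](CCCC)(CCCC)[Sn](CCCC)(CCCC)CCCC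
Why: Palladium-catalysed stannylation of an aryl iodide with a distannane (oxidative addition to zerovalent palladium, tin-to-palladium transmetalation, reductive elimination), with the distannane in excess to hold back Stille homocoupling.

**Step 5**
Reactants: 6 5,7-bis(benzyloxy)-4'-methoxy-8-(tributylstannyl)flavone
Product: 7 [5,7-bis(benzyloxy)-4'-methoxyflavon-8-yl]lead triacetate
Conditions: Pb(OAc)4 (1.1 equiv), Hg(OAc)2 (10 mol%), CHCl3, 40 °C; water wash, Celite, precipitation from hexane, used at once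
Reagents that add atoms: lead tetraacetate, CC(=O)O[Pb](OC(C)=O)(OC(C)=O)OC(C)=O
Why: Tin–lead exchange (Pinhey preparation of aryllead triacetates), in which the aryl group passes from tin through a catalytic arylmercury species to tetravalent lead, the water wash hydrolysing unused Pb(OAc)4 so that it cannot oxidise phenol 8 in the next step.

**Step 6**
Reactants: 7 [5,7-bis(benzyloxy)-4'-methoxyflavon-8-yl]lead triacetate; 8 3,5-bis(benzyloxy)phenol
Product: 11 8-[2,4-bis(benzyloxy)-6-hydroxyphenyl]-5,7-bis(benzyloxy)-4'-methoxyflavone, via aryl(aryloxy)lead diacetate 9 (not isolated), via 6-arylcyclohexa-2,4-dienone 10 (not isolated)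
Conditions: 8 (3 equiv), pyridine (4 equiv), CHCl3, 4 Å MS, rt to 40 °C, under argon
Reagents that add atoms: none
Why: One acetate on the tetravalent lead of 7 is exchanged for the phenoxide of 8 (pyridine as base and ligand) to give aryl(aryloxy)lead diacetate 9, which collapses by ligand coupling through the ortho carbon, with loss of Pb(OAc)2, to cyclohexadienone 10, and enolisation then restores the phenol in 11. This is the Pinhey ortho-C-arylation of phenols by aryllead triacetates, a reaction type known to accept 2,6-dioxygenated aryl ligands and to give tri- and tetra-ortho-substituted 2-hydroxybiaryls. No ring is closed, only the C8–C8'' bond is formed. No stereocentre persists, because the sp3 carbon of 10 is erased on tautomerisation and the new hindered axis, unspecified in the target, is produced as the racemate. The step needs C-arylation ortho to the hydroxyl instead of para attack or O-arylation, and one aryl transfer instead of two: delivery from lead bound to the phenol oxygen (the future O1'') fixes the ortho site, the mirror symmetry of 8 makes its two ortho carbons identical, and the excess of 8 together with the crowding around the hydroxyl of 11 should suppress a second arylation.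

**Step 7**
Reactants: 12 1-(benzyloxy)-4-iodobenzene; 13 methyl propiolate
Product: 14 methyl 3-[4-(benzyloxy)phenyl]prop-2-ynoate
Conditions: 13 (2.5 equiv, slow addition), PdCl2(PPh3)2 (2 mol%), CuI (4 mol%), K2CO3 (2 equiv), THF, 65 °C
Reagents that add atoms: none
Why: Sonogashira coupling in which the carbonate base replaces the usual amine, which would add to the electron-poor alkyne.

**Step 8**
Reactants: 11 8-[2,4-bis(benzyloxy)-6-hydroxyphenyl]-5,7-bis(benzyloxy)-4'-methoxyflavone; 14 methyl 3-[4-(benzyloxy)phenyl]prop-2-ynoate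
Product: 15 methyl (Z)-3-{3,5-bis(benzyloxy)-2-[5,7-bis(benzyloxy)-4'-methoxyflavon-8-yl]phenoxy}-3-[4-(benzyloxy)phenyl]prop-2-enoate
Conditions: 14 (1.5 equiv), Cs2CO3 (0.5 equiv), DMF, 80 °C
Reagents that add atoms: none
Why: Oxa-Michael addition (first stage of the Ruhemann flavone synthesis), in which the phenoxide attacks C3 of the ynoate to form the O1''–C2'' bond and anti protonation of the vinyl anion should place the aryloxy and ester groups cis (Z), the geometry that can close ring C.

**Step 9**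
Reactants: 15 methyl (Z)-3-{3,5-bis(benzyloxy)-2-[5,7-bis(benzyloxy)-4'-methoxyflavon-8-yl]phenoxy}-3-[4-(benzyloxy)phenyl]prop-2-enoate
Product: 16 (Z)-3-{3,5-bis(benzyloxy)-2-[5,7-bis(benzyloxy)-4'-methoxyflavon-8-yl]phenoxy}-3-[4-(benzyloxy)phenyl]prop-2-enoic acid
Conditions: LiOH·H2O (4 equiv), THF–MeOH–H2O, rt; then 1 M HCl to pH 3 at 0 °C
Reagents that add atoms: lithium hydroxide, [Li+].[OH-]
Why: Saponification by acyl-oxygen cleavage of an unhindered methyl ester, under conditions to which the benzyl ethers, the enol ether and the pyranone of the existing flavone should be inert.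

**Step 10**
Reactants: 16 (Z)-3-{3,5-bis(benzyloxy)-2-[5,7-bis(benzyloxy)-4'-methoxyflavon-8-yl]phenoxy}-3-[4-(benzyloxy)phenyl]prop-2-enoic acid
Product: 18 5,7,5'',7'',4'''-penta-O-benzyl-4'-O-methylcupressuflavone, via mixed trifluoroacetic anhydride 17 (not isolated)
Conditions: (CF3CO)2O (3 equiv), CH2Cl2, 0 °C to rt
Reagents that add atoms: trifluoroacetic anhydride, O=C(OC(=O)C(F)(F)F)C(F)(F)F (its trifluoroacetyl group is present only in 17 and leaves again on ring closure, so nothing from it remains in 18)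
Why: Intramolecular Friedel–Crafts acylation through the mixed anhydride closes the six-membered ring C at C4''–C4a'', the attacked carbon being the only free position ortho to O1'' and activated ortho and para by two benzyloxy groups, whereas ring B could react only meta to its benzyloxy group and the push–pull alkene can equilibrate under acid so that the cis arrangement needed for closure stays accessible.

**Step 11**
Reactants: 18 5,7,5'',7'',4'''-penta-O-benzyl-4'-O-methylcupressuflavone
Product: 19 cupressuflavone 4'-methyl ether (target)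
Conditions: H2 (1 atm), 10% Pd/C, THF–MeOH, rt
Reagents that add atoms: none
Why: Catalytic hydrogenolysis of the five benzyl aryl ethers, which cannot cleave the methyl ether and reduces the C2=C3 bonds of the two pyranones far more slowly, so the reaction is stopped when debenzylation is complete.

**Compound list**

1 | phloroglucinol | Oc1cc(O)cc(O)c1 | starting material
2 | ethyl 3-(4-methoxyphenyl)-3-oxopropanoate | CCOC(=O)CC(=O)c1ccc(OC)cc1 | starting material
3 | acacetin (5,7-dihydroxy-4'-methoxyflavone) | COc1ccc(-c2cc(=O)c3c(O)cc(O)cc3o2)cc1 | intermediate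
4 | 5,7-bis(benzyloxy)-4'-methoxyflavone | COc1ccc(-c2cc(=O)c3c(OCc4ccccc4)cc(OCc4ccccc4)cc3o2)cc1 | intermediate
5 | 5,7-bis(benzyloxy)-8-iodo-4'-methoxyflavone | COc1ccc(-c2cc(=O)c3c(OCc4ccccc4)cc(OCc4ccccc4)c(I)c3o2)cc1 | intermediate
6 | 5,7-bis(benzyloxy)-4'-methoxy-8-(tributylstannyl)flavone | COc1ccc(-c2cc(=O)c3c(OCc4ccccc4)cc(OCc4ccccc4)c([Sn](CCCC)(CCCC)CCCC)c3o2)cc1 | intermediate
7 | [5,7-bis(benzyloxy)-4'-methoxyflavon-8-yl]lead triacetate | COc1ccc(-c2cc(=O)c3c(OCc4ccccc4)cc(OCc4ccccc4)c([Pb](OC(C)=O)(OC(C)=O)OC(C)=O)c3o2)cc1 | intermediate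
8 | 3,5-bis(benzyloxy)phenol | Oc1cc(OCc2ccccc2)cc(OCc2ccccc2)c1 | starting material
9 | [5,7-bis(benzyloxy)-4'-methoxyflavon-8-yl][3,5-bis(benzyloxy)phenoxy]lead diacetate, not isolated | COc1ccc(-c2cc(=O)c3c(OCc4ccccc4)cc(OCc4ccccc4)c([Pb](OC(C)=O)(OC(C)=O)Oc4cc(OCc5ccccc5)cc(OCc5ccccc5)c4)c3o2)cc1 | intermediate
10 | 6-[5,7-bis(benzyloxy)-4'-methoxyflavon-8-yl]-3,5-bis(benzyloxy)cyclohexa-2,4-dien-1-one, racemic at C6, not isolated | COc1ccc(-c2cc(=O)c3c(OCc4ccccc4)cc(OCc4ccccc4)c(C4C(=O)C=C(OCc5ccccc5)C=C4OCc4ccccc4)c3o2)cc1 | intermediate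
11 | 8-[2,4-bis(benzyloxy)-6-hydroxyphenyl]-5,7-bis(benzyloxy)-4'-methoxyflavone, racemic about the biaryl axis | COc1ccc(-c2cc(=O)c3c(OCc4ccccc4)cc(OCc4ccccc4)c(-c4c(O)cc(OCc5ccccc5)cc4OCc4ccccc4)c3o2)cc1 | intermediate
12 | 1-(benzyloxy)-4-iodobenzene | Ic1ccc(OCc2ccccc2)cc1 | starting material
13 | methyl propiolate | C#CC(=O)OC | starting material
14 | methyl 3-[4-(benzyloxy)phenyl]prop-2-ynoate | COC(=O)C#Cc1ccc(OCc2ccccc2)cc1 | intermediate
15 | methyl (Z)-3-{3,5-bis(benzyloxy)-2-[5,7-bis(benzyloxy)-4'-methoxyflavon-8-yl]phenoxy}-3-[4-(benzyloxy)phenyl]prop-2-enoate | COC(=O)/C=C(\Oc1cc(OCc2ccccc2)cc(OCc2ccccc2)c1-c1c(OCc2ccccc2)cc(OCc2ccccc2)c2c(=O)cc(-c3ccc(OC)cc3)oc12)c1ccc(OCc2ccccc2)cc1 | intermediate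
16 | (Z)-3-{3,5-bis(benzyloxy)-2-[5,7-bis(benzyloxy)-4'-methoxyflavon-8-yl]phenoxy}-3-[4-(benzyloxy)phenyl]prop-2-enoic acid | OC(=O)/C=C(\Oc1cc(OCc2ccccc2)cc(OCc2ccccc2)c1-c1c(OCc2ccccc2)cc(OCc2ccccc2)c2c(=O)cc(-c3ccc(OC)cc3)oc12)c1ccc(OCc2ccccc2)cc1 | intermediate
17 | mixed anhydride of acid 16 with trifluoroacetic acid (Z), not isolated | FC(F)(F)C(=O)OC(=O)/C=C(\Oc1cc(OCc2ccccc2)cc(OCc2ccccc2)c1-c1c(OCc2ccccc2)cc(OCc2ccccc2)c2c(=O)cc(-c3ccc(OC)cc3)oc12)c1ccc(OCc2ccccc2)cc1 | intermediate
18 | 5,7,5'',7'',4'''-penta-O-benzyl-4'-O-methylcupressuflavone, racemic about the C8–C8'' axis | COc1ccc(-c2cc(=O)c3c(OCc4ccccc4)cc(OCc4ccccc4)c(-c4c(OCc5ccccc5)cc(OCc5ccccc5)c5c(=O)cc(-c6ccc(OCc7ccccc7)cc6)oc45)c3o2)cc1 | intermediate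
19 | cupressuflavone 4'-methyl ether, racemic about the C8–C8'' axis | COc1ccc(-c2cc(=O)c3c(O)cc(O)c(-c4c(O)cc(O)c5c(=O)cc(-c6ccc(O)cc6)oc45)c3o2)cc1 | target

**Step count and risks**

Total step count: 11. Longest linear sequence: 10 steps (steps 1 to 6 and 8 to 11, from phloroglucinol); step 7 is a one-step side branch.

Steps most likely to fail:

1. **Step 6 (ligand coupling).** The electron-rich phenoxide may be oxidised by tetravalent lead instead of being arylated, or aryl transfer at the doubly flanked C8 may be slower than protodeplumbation. The fallback sets out from iodide 5 and comes back at 18 by Suzuki–Miyaura coupling of two complete flavone halves. Purchased apigenin is benzylated (BnBr, K2CO3, DMF, 80 °C) to 5,7,4'-tris(benzyloxy)flavone F1. This is iodinated at C8 (NIS, cat. TFA) to 5,7,4'-tris(benzyloxy)-8-iodoflavone F2 and borylated (B2pin2, PdCl2(dppf), KOAc, dioxane, 90 °C) to 5,7,4'-tris(benzyloxy)-8-(4,4,5,5-tetramethyl-1,3,2-dioxaborolan-2-yl)flavone F3. Cross-coupling of F3 with 5 (Pd(OAc)2, SPhos, K3PO4, toluene–water, 100 °C) would give 18 and make steps 8 to 10 unnecessary. The price is a congested palladium-mediated coupling that depends on the bulky biarylphosphine.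

2. **Step 4 (stannylation).** Oxidative addition and transmetalation at the di-ortho-substituted iodide may be slow, so that reductive loss of iodine and homocoupling of the new stannane with unreacted 5 take over. The fallback sets out from 5 and comes back at 7 through boron instead of tin. Miyaura borylation (B2pin2, Pd(OAc)2, SPhos, KOAc, dioxane, 90 °C) gives 5,7-bis(benzyloxy)-4'-methoxy-8-(4,4,5,5-tetramethyl-1,3,2-dioxaborolan-2-yl)flavone F4. The pinacol is removed oxidatively (NaIO4, NH4OAc, acetone–water, rt) to give [5,7-bis(benzyloxy)-4'-methoxyflavon-8-yl]boronic acid F5. Boron–lead exchange (Pb(OAc)4, cat. Hg(OAc)2, CHCl3, 40 °C) then delivers 7.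

3. **Step 10 (Friedel–Crafts closure).** Acid-induced cleavage of the aryl vinyl ether, or loss and migration of benzyl groups on the electron-rich rings, may outrun acylation. The fallback sets out from 11 and comes back at 18 with the bond order reversed (C4''–C4a'' first, O1''–C2'' last). C-acetylation at the free carbon ortho to the hydroxyl (Ac2O, BF3·OEt2, rt, O-acetate then boron-templated Fries shift) gives 8-[3-acetyl-4,6-bis(benzyloxy)-2-hydroxyphenyl]-5,7-bis(benzyloxy)-4'-methoxyflavone F6. Claisen–Schmidt condensation with purchased 4-(benzyloxy)benzaldehyde (KOH, EtOH–THF, rt) gives the chalcone 8-{4,6-bis(benzyloxy)-3-[(E)-3-(4-benzyloxyphenyl)prop-2-enoyl]-2-hydroxyphenyl}-5,7-bis(benzyloxy)-4'-methoxyflavone F7. Oxidative cyclisation (I2 cat., DMSO, 120 °C) closes ring C to 18.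

**Further compounds**

F1 | step 6 | 5,7,4'-tris(benzyloxy)flavone | O=c1cc(-c2ccc(OCc3ccccc3)cc2)oc2cc(OCc3ccccc3)cc(OCc3ccccc3)c12
F2 | step 6 | 5,7,4'-tris(benzyloxy)-8-iodoflavone | O=c1cc(-c2ccc(OCc3ccccc3)cc2)oc2c(I)c(OCc3ccccc3)cc(OCc3ccccc3)c12
F3 | step 6 | 5,7,4'-tris(benzyloxy)-8-(4,4,5,5-tetramethyl-1,3,2-dioxaborolan-2-yl)flavone | O=c1cc(-c2ccc(OCc3ccccc3)cc2)oc2c(B3OC(C)(C)C(C)(C)O3)c(OCc3ccccc3)cc(OCc3ccccc3)c12
F4 | step 4 | 5,7-bis(benzyloxy)-4'-methoxy-8-(4,4,5,5-tetramethyl-1,3,2-dioxaborolan-2-yl)flavone | COc1ccc(-c2cc(=O)c3c(OCc4ccccc4)cc(OCc4ccccc4)c(B4OC(C)(C)C(C)(C)O4)c3o2)cc1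
F5 | step 4 | [5,7-bis(benzyloxy)-4'-methoxyflavon-8-yl]boronic acid | COc1ccc(-c2cc(=O)c3c(OCc4ccccc4)cc(OCc4ccccc4)c(B(O)O)c3o2)cc1
F6 | step 10 | 8-[3-acetyl-4,6-bis(benzyloxy)-2-hydroxyphenyl]-5,7-bis(benzyloxy)-4'-methoxyflavone | COc1ccc(-c2cc(=O)c3c(OCc4ccccc4)cc(OCc4ccccc4)c(-c4c(O)c(C(C)=O)c(OCc5ccccc5)cc4OCc4ccccc4)c3o2)cc1
F7 | step 10 | 8-{4,6-bis(benzyloxy)-3-[(E)-3-(4-benzyloxyphenyl)prop-2-enoyl]-2-hydroxyphenyl}-5,7-bis(benzyloxy)-4'-methoxyflavone | COc1ccc(-c2cc(=O)c3c(OCc4ccccc4)cc(OCc4ccccc4)c(-c4c(O)c(C(=O)/C=C/c5ccc(OCc6ccccc6)cc5)c(OCc5ccccc5)cc4OCc4ccccc4)c3o2)cc1
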